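| setting | grey | violet | teal | red | east | south |
|---|---|---|---|---|---|---|
| substrate | 1.1 M | 1.1 M | 1.1 M | 1.1 M | 1.1 M | 1.1 M |
| partner | 2 equiv | 2 equiv | 2 equiv | 1.4 equiv | 2.00 equiv | 0.500 equiv |
| initiator | 0.38 mol% | 1 mol% | 2.1 mol% | 0.53 mol% | 0.53 mol% | 2 mol% |
| remark | run made earlier | run made earlier | run made earlier | run made earlier |  |  |
| time |  |  |  |  | 2.0 min | 0.60 min |

| run | time / s | product / % | substrate / % |
|---|---|---|---|
| grey | 10.0 | 13.2 | 86.9 |
| grey | 15.0 | 19.9 | 80.7 |
| grey | 30.0 | 34.8 | 65.3 |
| grey | 40.0 | 41.9 | 57.6 |
| grey | 60.0 | 55.5 | 44.3 |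
| violet | 10.0 | 20.5 | 78.8 |
| violet | 15.0 | 30.7 | 69.9 |
| violet | 30.0 | 51.5 | 48.2 |
| violet | 60.0 | 78.7 | 21.2 |
| teal | 12.0 | 34.9 | 64.0 |
| teal | 25.0 | 61.9 | 38.4 |
| teal | 40.0 | 79.8 | 18.9 |
| teal | 50.0 | 85.6 | 11.5 |
| teal | 60.0 | 91.0 | 7.6 |
| red | 10.0 | 11.9 | 87.7 |
| red | 15.0 | 17.2 | 83.4 |
| red | 30.0 | 29.4 | 69.6 |
| red | 60.0 | 47.1 | 51.6 |

(readings scatter by 0.5 percentage points)

- the earlier runs were read with a standard deviation of 0.5 percentage points

1. which of the two ends with the higher amount of product, in percent of the substrate charged ("neither" if they lie within 2 percentage points) (east / south / neither)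
2. product at the end, in percent of the substrate charged, east
3. product at the end, in percent of the substrate charged, south

1. A small charge of partner, 0.500 equiv in south, caps product there at a fraction 0.5 of the substrate charged, if each product takes one partner. Partner is then south's limiting reagent, and substrate is east's. So we need two times, a clock for each limiting reagent. Run time over clock is the reach, and we take exp(-reach) as the fraction of that charge left.

2. Product read at 30.0 s in grey gives a partner clock of 157 s. Brought to grey's loading by the root of the loading ratio, red at 1.4 equiv reads 150 s, and teal reads 159 s. In these runs the clock follows the root of the loading and barely follows the partner charge. From teal, south gets 69.2 s as its partner clock, the time in which the fraction of partner left falls by the natural factor e.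

3. Grey's substrate, scaled the same way, gives east a substrate clock of 62.4 s. East's reach is 1.92, so we expect 85.4% product. South's reach is 0.520, so we expect 20.3%, less than east.

4. The forecast says east, with 83% and 24%, noting “partner is limiting, capping product at 50%”. It names the same winner as we do, but our figures are 85.4% and 20.3%.

5. The flasks give 83.3% in east and 21.4% in south, so east ends higher, and the forecast held. South ends with 57% of its partner left, where its reach gave 59.5%.

    initiator → 2 initiating radical (k = 0.0189 s⁻¹)
    substrate + initiating radical → chain carrier (k = 8300 L mol⁻¹ s⁻¹)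
    partner + chain carrier → product + initiating radical (k = 8710 L mol⁻¹ s⁻¹)
    2 initiating radical → ended chains A (k = 4.00 × 10⁶ L mol⁻¹ s⁻¹)
    2 chain carrier → ended chains B (k = 9.30 × 10⁷ L mol⁻¹ s⁻¹)

6. A neighbour of south holds 0.120 equiv of partner at the same loading and time. We take its clock and reach as in south, so we expect 4.87% product. That neighbour gives 5.16%, with 57% of its partner left.

(The numbers in the tables were computed for an exercise, and the scatter is random.)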